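**Retrosynthetic overview**
1. Atom numbers used: ring C1 (C=O), C2 (C–CH2OAc), C3 (=CH), C4 (CHOH), C5 and C6 (oxirane carbons; C5 carries the chain C1'–C12').
2. Last bond: C5'–C6' by Stille coupling of dienyl iodide 19 with alkenylstannane 25, so the triene is formed at the very end.
3. Carbocycle: closed at C2–C3 from the acyclic vinyl ketone aldehyde 15. The unit C1(=O)–C2(CH2OAc)=C3H is the 1,3-transposed acetate of a Morita–Baylis–Hillman adduct, so cyclisation, acetylation and acetate shift run in one flask.
4. Enabling feature: the oxirane C5–C6 holds the acyl carbon C1 (on C6) and the formyl-bearing C4 (on C5) cis to each other, and C6 cannot form an enolate, so only C2 can attack C3 and a six-membered ring results.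
5. C1', C5 and C4 come from C2, C3 and C4 of L-arabinose (sugar C1 becomes C2', sugar C5 becomes C3). Ring order: oxirane first (on the furanos-3-ulose), then a temporary 1,3-dioxane, then the carbocycle.

Key step: step 13

Remark: in step 3 the stabilised ylide is assumed to place the amide carbonyl on the side of sugar C2 (Z alkene), as expected on steric grounds; the E isomer can also be used (fallback for step 3).

**Route**

Step 1
Reactants: 1 L-arabinose
Product: 3 5-O-(tert-butyldiphenylsilyl)-1,2-O-isopropylidene-β-L-arabinofuranose, via 5-O-TBDPS-L-arabinofuranose 2 (not isolated)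
Conditions: TBDPSCl, imidazole, DMF, 0 °C to rt; then 2,2-dimethoxypropane, TsOH (cat.), acetone, rt
Reagents that add atoms: tert-butyl(chloro)diphenylsilane CC(C)(C)[Si](Cl)(c1ccccc1)c1ccccc1; 2,2-dimethoxypropane COC(C)(C)OC
Why: Silylation of the only primary hydroxyl (present in the furanose form) locks the furanose, and acetal exchange then takes the cis-1,2-diol, which leaves O3 as the single free hydroxyl and keeps all three sugar stereocentres.

Step 2
Reactants: 3 5-O-TBDPS-1,2-O-isopropylidene-β-L-arabinofuranose
Product: 4 5-O-TBDPS-1,2-O-isopropylidene-β-L-threo-pentofuranos-3-ulose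
Conditions: Dess–Martin periodinane, CH2Cl2, 0 °C to rt
Reagents that add atoms: none
Why: Dess–Martin oxidation of the single secondary alcohol under non-basic conditions, chosen so that sugar C4 next to the new ketone does not epimerise.

Step 3
Reactants: 4 5-O-TBDPS-1,2-O-isopropylidene-β-L-threo-pentofuranos-3-ulose
Product: 5 (Z)-3-deoxy-3-C-[2-(methoxy(methyl)amino)-2-oxoethylidene]-5-O-TBDPS-1,2-O-isopropylidene-β-L-threo-pentofuranose
Conditions: Ph3P=CHC(O)N(OMe)Me, CH2Cl2, rt to 40 °C
Reagents that add atoms: N-methoxy-N-methyl-2-(triphenylphosphoranylidene)acetamide CON(C)C(=O)C=P(c1ccccc1)(c1ccccc1)c1ccccc1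
Why: Wittig olefination of the electron-poor furanos-3-ulose with a neutral stabilised ylide, in which the amide carbonyl should turn toward sugar C2 and away from the bulkier silyloxymethyl-bearing C4 (Z alkene).

Step 4
Reactants: 5 (Z)-enamide
Product: 6 3-C-[(1S)-1-hydroxy-2-(methoxy(methyl)amino)-2-oxoethyl]-5-O-TBDPS-1,2-O-isopropylidene-β-L-arabinofuranose
Conditions: K2OsO2(OH)4 (cat.), N-methylmorpholine N-oxide, citric acid, t-BuOH/H2O, rt
Reagents that add atoms: N-methylmorpholine N-oxide C[N+]1([O-])CCOCC1; water O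
Why: Osmium-catalysed syn-dihydroxylation from the face opposite to the acetonide and the C4 side chain (both on the lower face) sets the tertiary C–O of the future C5 and, through the Z geometry, the S carbinol on the future C6.

Step 5
Reactants: 6 diol
Product: 8 3,1'-anhydro-3-C-[(1R)-1-hydroxy-2-(methoxy(methyl)amino)-2-oxoethyl]-5-O-TBDPS-1,2-O-isopropylidene-β-L-arabinofuranose (spiro-oxirane; oxirane O anti to the acetonide, amide cis to sugar C4), via secondary mesylate 7 (not isolated)
Conditions: MsCl, Et3N, CH2Cl2, 0 °C; then K2CO3, MeOH, rt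
Reagents that add atoms: none
Why: Selective sulfonylation of the secondary α-hydroxy amide hydroxyl followed by intramolecular SN2 displacement by the tertiary alkoxide (glycidic amide formation from an α-sulfonyloxy-β-hydroxy carbonyl compound) inverts the future C6 and so places the acyl group cis to sugar C4.

Step 6
Reactants: 8 spiro-oxirane acetonide
Product: 9 3,1'-anhydro-3-C-[(1R)-1-hydroxy-2-(methoxy(methyl)amino)-2-oxoethyl]-5-O-TBDPS-L-arabinofuranose (lactol, anomer mixture)
Conditions: CF3CO2H/H2O, 0 °C
Reagents that add atoms: none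
Why: Acid hydrolysis of the 1,2-O-isopropylidene acetal, tolerated because the oxirane is flanked by two oxygenated carbons and an acyl group (deactivated toward acid opening) and the silyl ether and Weinreb amide are acid-stable.

Step 7
Reactants: 9 lactol
Product: 10 (2R,3R)-3-[(1S)-2-(tert-butyldiphenylsilyloxy)-1-hydroxyethyl]-3-[(1S,2E)-1-hydroxy-3-methyl-4-oxobut-2-en-1-yl]-N-methoxy-N-methyloxirane-2-carboxamide
Conditions: Ph3P=C(CH3)CHO, toluene, 70 °C
Reagents that add atoms: 2-(triphenylphosphoranylidene)propanal CC(C=O)=P(c1ccccc1)(c1ccccc1)c1ccccc1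
Why: Wittig olefination of the lactol through its open hydroxy aldehyde form with an α-branched stabilised ylide gives the E trisubstituted enal (C2'=C3') and frees the two hydroxyls at C1' and C4.

Step 8
Reactants: 10 enal diol
Product: 11 acetonide of 10 (2,2-dimethyl-1,3-dioxane across the oxygens at C1' and C4; stereocentres as in 10)
Conditions: 2-methoxypropene, PPTS (cat.), CH2Cl2, 0 °C to rt
Reagents that add atoms: 2-methoxypropene COC(C)=C
Why: Acid-catalysed acetal formation ties the anti-1,3-diol into one temporary dioxane ring under conditions that leave the conjugated aldehyde and the oxirane alone.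

Step 9
Reactants: 11 enal acetonide
Product: 12 (1E,3E)-dienyl iodide (C2'=C3'(CH3)–C4'H=C5'H–I in place of the enal of 11)
Conditions: CrCl2, CHI3, THF, 0 °C to rt, dark
Reagents that add atoms: iodoform IC(I)I
Why: Takai olefination converts the hindered conjugated aldehyde into the E alkenyl iodide, while Weinreb amide, silyl ether and acetal are inert to the geminal dichromium reagent.

Step 10
Reactants: 12 dienyl iodide silyl ether
Product: 13 primary alcohol at C3 (TBDPS removed)
Conditions: Bu4NF, AcOH, THF, 0 °C to rt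
Reagents that add atoms: none
Why: Buffered fluoride cleaves the only silyl ether and leaves oxirane, amide, acetal and iodo diene untouched.

Step 11
Reactants: 13 hydroxy Weinreb amide
Product: 14 vinyl ketone (C1(=O)–CH=CH2 on oxirane C6; free C3–OH)
Conditions: CH2=CHMgBr (excess), THF, −78 to −40 °C; poured into cold aq. NH4Cl
Reagents that add atoms: vinylmagnesium bromide C=C[Mg]Br
Why: Weinreb ketone synthesis stops at the stable magnesium chelate, so a single vinyl group is added next to the oxirane, and the cold acidic quench prevents conjugate addition of the released hydroxylamine.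

Step 12
Reactants: 14 hydroxy vinyl ketone
Product: 15 vinyl ketone aldehyde (C3 formyl group on C4; used at once)
Conditions: Dess–Martin periodinane, CH2Cl2, 0 °C
Reagents that add atoms: none
Why: Dess–Martin oxidation of the primary alcohol is neutral and fast and does not touch the vinyl ketone, the oxirane or the α-alkoxy stereocentre C4.

Step 13
Reactants: 15 vinyl ketone aldehyde
Product: 18 acetonide-protected 2-(acetoxymethyl)cyclohexenone (carbocycle C1–C6 with C2=C3, CH2OAc on C2, oxirane C5–C6, dioxane across O4 and O1', iodo diene side chain), via methylene hydroxy ketone 16 (not isolated), via allylic acetate 17 (not isolated)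
Conditions: PMe3 (cat.), THF/t-BuOH, high dilution, rt; then Ac2O, DMAP (cat.), DABCO, rt to 45 °C
Reagents that add atoms: acetic anhydride CC(=O)OC(C)=O
Why: Trimethylphosphine adds to the terminal carbon of the vinyl ketone and the phosphonium enolate attacks the aldehyde carbon C3 through its α-carbon C2 (intramolecular Morita–Baylis–Hillman reaction); proton transfer and loss of the phosphine give the 2-methylene-3-hydroxycyclohexanone 16, acetylation gives 17, and DABCO then adds in SN2' fashion to the exocyclic methylene, expels the C3 acetate and is displaced by acetate at the CH2 carbon, so that the double bond ends at C2=C3 and the acetate on the primary carbon. The closest known reaction types are the phosphine-catalysed intramolecular Morita–Baylis–Hillman cyclisation of enone aldehydes, including acryloyl units tethered through their carbonyl group, and the amine-catalysed 1,3-transposition of Morita–Baylis–Hillman acetates to 2-(acetoxymethyl)-2-enones. The cyclohexenone ring closes in a 6-(enolexo)-exo-trig aldol mode. The only new stereocentre, the carbinol C3 of 16, is not controlled and need not be, because both epimers converge when C3 becomes sp2 in 18, while C4, C5, C6 and C1' are untouched. The step needs C2 as the only nucleophile and ring closure faster than oligomerisation of the vinyl ketone or enolisation of the aldehyde: C6 is an oxirane carbon that cannot form an enolate, the cis oxirane and the dioxane ring hold C2 and C3 within reach, the catalyst is a weak base, and high dilution is used. The conjugated, endocyclic, trisubstituted alkene with the primary acetate is the thermodynamic end point of the reversible acetate shift.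

Step 14
Reactants: 18 acetonide
Product: 19 [(1R,5S,6R)-5-hydroxy-6-[(1S,2E,4E)-1-hydroxy-5-iodo-3-methylpenta-2,4-dien-1-yl]-2-oxo-7-oxabicyclo[4.1.0]hept-3-en-3-yl]methyl acetate
Conditions: AcOH/H2O/THF, 40 °C
Reagents that add atoms: none
Why: Mild acid hydrolysis removes the strained acetonide of the anti-1,3-diol before the acid-sensitive triene exists, and the allylic acetate, the acyl-deactivated oxirane and the iodo diene should survive.

Step 15
Reactants: 20 4-pentyn-1-ol
Product: 21 (E)-5-iodo-4-methylpent-4-en-1-ol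
Conditions: Me3Al, Cp2ZrCl2 (cat.), CH2Cl2, 0 °C to rt; then I2, THF, −30 °C
Reagents that add atoms: trimethylaluminium C[Al](C)C; iodine II
Why: Negishi zirconium-catalysed carboalumination adds methyl and aluminium syn across the terminal alkyne (methyl to the internal carbon), and iodinolysis with retention gives the E iodide.

Step 16
Reactants: 21 (E)-5-iodo-4-methylpent-4-en-1-ol
Product: 22 (E)-5-iodo-4-methylpent-4-enal
Conditions: Dess–Martin periodinane, CH2Cl2, rt
Reagents that add atoms: none
Why: Dess–Martin oxidation of a primary alcohol to the aldehyde without touching the alkenyl iodide.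

Step 17
Reactants: 22 (E)-5-iodo-4-methylpent-4-enal
Product: 23 ethyl (2Z,6E)-7-iodo-2,6-dimethylhepta-2,6-dienoate
Conditions: (CF3CH2O)2P(O)CH(CH3)CO2Et, KN(SiMe3)2, 18-crown-6, THF, −78 °C
Reagents that add atoms: ethyl 2-[bis(2,2,2-trifluoroethoxy)phosphoryl]propanoate CCOC(=O)C(C)P(=O)(OCC(F)(F)F)OCC(F)(F)F
Why: Still–Gennari olefination, in which fast elimination from the kinetic adduct of the electron-poor phosphonate gives the Z trisubstituted enoate (C10'=C11').

Step 18
Reactants: 23 Z enoate
Product: 24 (2Z,6E)-7-iodo-2,6-dimethylhepta-2,6-dien-1-ol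
Conditions: i-Bu2AlH, CH2Cl2, −78 °C
Reagents that add atoms: none
Why: 1,2-Reduction of the conjugated ester to the allylic alcohol with retention of both alkene geometries.

Step 19
Reactants: 24 alkenyl iodide
Product: 25 (2Z,6E)-2,6-dimethyl-7-(trimethylstannyl)hepta-2,6-dien-1-ol
Conditions: Me3SnSnMe3, Pd(PPh3)4 (cat.), i-Pr2NEt, toluene, 80 °C
Reagents that add atoms: hexamethylditin C[Sn](C)(C)[Sn](C)(C)C
Why: Palladium-catalysed stannylation of an alkenyl iodide (oxidative addition to zerovalent palladium, transmetalation with the ditin, reductive elimination) proceeds with retention of the E geometry and tolerates the free hydroxyl.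

Step 20
Reactants: 19 dienyl iodide; 25 alkenylstannane
Product: 26 [(1R,5S,6R)-6-[(1S,2E,4E,6E,10Z)-1,12-dihydroxy-3,7,11-trimethyldodeca-2,4,6,10-tetraen-1-yl]-5-hydroxy-2-oxo-7-oxabicyclo[4.1.0]hept-3-en-3-yl]methyl acetate (target)
Conditions: Pd2(dba)3 (cat.), AsPh3, N-methylpyrrolidone, rt, dark
Reagents that add atoms: none
Why: Stille coupling joins C5' and C6' with retention of both alkene geometries under neutral conditions that should tolerate the free hydroxyls, the epoxy enone and the allylic acetate.

**Compound list**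
1 | L-arabinose | O=C[C@H](O)[C@@H](O)[C@@H](O)CO | starting material
2 | 5-O-TBDPS-L-arabinofuranose (anomer mixture) | OC1O[C@@H](CO[Si](c2ccccc2)(c2ccccc2)C(C)(C)C)[C@H](O)[C@H]1O | intermediate
3 | 5-O-TBDPS-1,2-O-isopropylidene-β-L-arabinofuranose | CC1(C)O[C@H]2O[C@@H](CO[Si](c3ccccc3)(c3ccccc3)C(C)(C)C)[C@H](O)[C@H]2O1 | intermediate
4 | 5-O-TBDPS-1,2-O-isopropylidene-β-L-threo-pentofuranos-3-ulose | CC1(C)O[C@H]2O[C@@H](CO[Si](c3ccccc3)(c3ccccc3)C(C)(C)C)C(=O)[C@H]2O1 | intermediate
5 | (Z)-exocyclic enamide (amide carbonyl syn to sugar C2) | CC1(C)O[C@H]2O[C@@H](CO[Si](c3ccccc3)(c3ccccc3)C(C)(C)C)/C(=C/C(=O)N(C)OC)[C@H]2O1 | intermediate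
6 | diol (tertiary OH anti to the acetonide, exocyclic carbinol S) | CC1(C)O[C@H]2O[C@@H](CO[Si](c3ccccc3)(c3ccccc3)C(C)(C)C)[C@@](O)([C@H](O)C(=O)N(C)OC)[C@H]2O1 | intermediate
7 | secondary mesylate of 6 | CC1(C)O[C@H]2O[C@@H](CO[Si](c3ccccc3)(c3ccccc3)C(C)(C)C)[C@@](O)([C@H](OS(C)(=O)=O)C(=O)N(C)OC)[C@H]2O1 | intermediate
8 | spiro-oxirane glycidic Weinreb amide (oxirane CH R, amide cis to sugar C4) | CC1(C)O[C@H]2O[C@@H](CO[Si](c3ccccc3)(c3ccccc3)C(C)(C)C)[C@]4(O[C@H]4C(=O)N(C)OC)[C@H]2O1 | intermediate
9 | spiro-oxirane lactol (anomer mixture) | OC1O[C@@H](CO[Si](c2ccccc2)(c2ccccc2)C(C)(C)C)[C@]3(O[C@H]3C(=O)N(C)OC)[C@H]1O | intermediate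
10 | (E)-enal diol, (2R,3R)-oxirane-2-carboxamide of step 7 | O=C/C(C)=C/[C@H](O)[C@@]1(O[C@H]1C(=O)N(C)OC)[C@@H](O)CO[Si](c1ccccc1)(c1ccccc1)C(C)(C)C | intermediate
11 | enal 1,3-dioxane acetonide | O=C/C(C)=C/[C@@H]1OC(C)(C)O[C@@H](CO[Si](c2ccccc2)(c2ccccc2)C(C)(C)C)[C@]13O[C@H]3C(=O)N(C)OC | intermediate
12 | (1E,3E)-dienyl iodide acetonide silyl ether | I/C=C/C(C)=C/[C@@H]1OC(C)(C)O[C@@H](CO[Si](c2ccccc2)(c2ccccc2)C(C)(C)C)[C@]13O[C@H]3C(=O)N(C)OC | intermediate
13 | primary alcohol Weinreb amide | I/C=C/C(C)=C/[C@@H]1OC(C)(C)O[C@@H](CO)[C@]13O[C@H]3C(=O)N(C)OC | intermediate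
14 | hydroxy vinyl ketone | I/C=C/C(C)=C/[C@@H]1OC(C)(C)O[C@@H](CO)[C@]13O[C@H]3C(=O)C=C | intermediate
15 | vinyl ketone aldehyde | I/C=C/C(C)=C/[C@@H]1OC(C)(C)O[C@@H](C=O)[C@]13O[C@H]3C(=O)C=C | intermediate
16 | 2-methylene-3-hydroxycyclohexanone (C3 epimer mixture) | C=C1C(O)[C@@H]2OC(C)(C)O[C@@H](/C=C(C)/C=C/I)[C@@]23O[C@H]3C1=O | intermediate
17 | C3 acetate of 16 | C=C1C(OC(C)=O)[C@@H]2OC(C)(C)O[C@@H](/C=C(C)/C=C/I)[C@@]23O[C@H]3C1=O | intermediate
18 | acetonide-protected 2-(acetoxymethyl)cyclohexenone | CC(=O)OCC1=C[C@@H]2OC(C)(C)O[C@@H](/C=C(C)/C=C/I)[C@@]23O[C@H]3C1=O | intermediate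
19 | epoxy enone diol with iodo diene side chain | CC(=O)OCC1=C[C@H](O)[C@@]2([C@@H](O)/C=C(C)/C=C/I)O[C@H]2C1=O | intermediate
20 | 4-pentyn-1-ol | C#CCCCO | starting material
21 | (E)-5-iodo-4-methylpent-4-en-1-ol | OCCC/C(C)=C/I | intermediate
22 | (E)-5-iodo-4-methylpent-4-enal | O=CCC/C(C)=C/I | intermediate
23 | ethyl (2Z,6E)-7-iodo-2,6-dimethylhepta-2,6-dienoate | CCOC(=O)/C(C)=C\CC/C(C)=C/I | intermediate
24 | (2Z,6E)-7-iodo-2,6-dimethylhepta-2,6-dien-1-ol | OC/C(C)=C\CC/C(C)=C/I | intermediate
25 | (2Z,6E)-2,6-dimethyl-7-(trimethylstannyl)hepta-2,6-dien-1-ol | OC/C(C)=C\CC/C(C)=C/[Sn](C)(C)C | intermediate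
26 | CNP0305847.1 | CC(=O)OCC1=C[C@H](O)[C@@]2([C@@H](O)/C=C(C)/C=C/C=C(\C)CC/C=C(/C)CO)O[C@H]2C1=O | target

**Step count and risks**
Total step count: 20. Longest linear sequence: 15 steps (steps 1 to 14, then step 20).

Steps most likely to fail:

Step 13 (ring closure at C2–C3). The phosphonium enolate may be consumed by intermolecular oligomerisation of the vinyl ketone, the aldehyde may enolise and open the oxirane by β-elimination before the ring closes, or the acetate shift may stop at the branched acetate. The fallback closes the same bond by ring-closing metathesis and sets out from 13. Dess–Martin oxidation gives the aldehyde Weinreb amide F1. Methylenation with Ph3P=CH2 gives the terminal alkene F2. Addition of 2-lithio-3-(tert-butyldimethylsilyloxy)propene (from the bromide and t-BuLi) to the Weinreb amide gives the dienone F3. Ring closure with the second-generation Hoveyda–Grubbs catalyst gives the cyclohexenone silyl ether F4. HF·pyridine frees the primary allylic alcohol F5, and acetylation (Ac2O, pyridine) comes back to the route at 18.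

Step 3 (alkene geometry). The Wittig reaction may give poor control of the alkene geometry or mainly the E isomer, and the mildly basic ylide may epimerise the carbon next to the ketone. The fallback sets out from 4 and uses the E-configured enamide F6 instead of discarding it. Direct, stereospecific oxygen transfer from dimethyldioxirane to the same upper face gives the oxirane with the amide cis to sugar C4, because syn epoxidation of the E alkene and dihydroxylation with invertive closure of the Z alkene lead to the same configuration. It comes back to the route at 8.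

Step 9 (alkenyl iodide). Electron transfer from divalent chromium to the glycidic amide may open the oxirane reductively, or E selectivity may erode. The fallback sets out from 11. Ohira–Bestmann homologation (dimethyl (1-diazo-2-oxopropyl)phosphonate, K2CO3, MeOH) gives the enyne F7. Palladium-catalysed syn-hydrostannation (Bu3SnH, PdCl2(PPh3)2) gives the (E)-dienylstannane F8, and iododestannylation with I2 comes back to the route at 12.

Further compounds
F1 | step 13 | aldehyde Weinreb amide (C3 formyl, from 13) | I/C=C/C(C)=C/[C@@H]1OC(C)(C)O[C@@H](C=O)[C@]13O[C@H]3C(=O)N(C)OC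
F2 | step 13 | terminal alkene Weinreb amide (vinyl group on C4) | I/C=C/C(C)=C/[C@@H]1OC(C)(C)O[C@@H](C=C)[C@]13O[C@H]3C(=O)N(C)OC
F3 | step 13 | dienone with 2-(tert-butyldimethylsilyloxymethyl)vinyl ketone | I/C=C/C(C)=C/[C@@H]1OC(C)(C)O[C@@H](C=C)[C@]13O[C@H]3C(=O)C(=C)CO[Si](C)(C)C(C)(C)C
F4 | step 13 | cyclohexenone silyl ether (CH2OTBS on C2) | CC(C)(C)[Si](C)(C)OCC1=C[C@@H]2OC(C)(C)O[C@@H](/C=C(C)/C=C/I)[C@@]23O[C@H]3C1=O
F5 | step 13 | primary allylic alcohol (CH2OH on C2) | OCC1=C[C@@H]2OC(C)(C)O[C@@H](/C=C(C)/C=C/I)[C@@]23O[C@H]3C1=O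
F6 | step 3 | (E)-exocyclic enamide (amide carbonyl syn to sugar C4) | CC1(C)O[C@H]2O[C@@H](CO[Si](c3ccccc3)(c3ccccc3)C(C)(C)C)/C(=C\C(=O)N(C)OC)[C@H]2O1
F7 | step 9 | (E)-enyne acetonide | C#C/C(C)=C/[C@@H]1OC(C)(C)O[C@@H](CO[Si](c2ccccc2)(c2ccccc2)C(C)(C)C)[C@]13O[C@H]3C(=O)N(C)OC
F8 | step 9 | (1E,3E)-dienyl tributylstannane | CCCC[Sn](CCCC)(CCCC)/C=C/C(C)=C/[C@@H]1OC(C)(C)O[C@@H](CO[Si](c2ccccc2)(c2ccccc2)C(C)(C)C)[C@]13O[C@H]3C(=O)N(C)OC
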